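**Plan**

- Numbering: chain C1 (C=O) to C11; ring A is the phloroglucinol ring (C1'–C6'); ring B is the monophenol ring (C1''–C6'', chain on C1'', OH on C2'').
- Retrosynthesis: the three ring A hydroxyls go back to methyl ethers and the C2''–OH to a C2''–B bond. Ring B is then cut at C1''–C6'' and C2''–C3'', giving a boron-capped alkyne (C1''≡C2'') and the C3–C6 diene of 2H-pyran-2-one. Last to be cut are the alkynyl C–B bond, the ketone bond C1–C1' (Friedel–Crafts) and the chain bond C11–C1'' (acetylide alkylation).
- Forward: C11–C1'' is made first (terminal alkyne), ring A is attached at C1–C1', the alkyne terminus is borylated, ring B is built by Diels–Alder/retro-Diels–Alder benzannulation with loss of CO2, and C–B oxidation plus demethylation finish the target.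
- Enabling feature: ring B has only two substituents, on the adjacent carbons C1'' and C2'', next to four contiguous unsubstituted CH carbons C3''–C6''. It therefore maps onto a disubstituted alkyne plus an unsubstituted pyrone diene, and either orientation of addition gives the same arene.
- Stereochemistry: the target has no stereocentre and no stereogenic double bond, so nothing needs to be controlled.

Key step: step 4

**Route**

Step 1
Reactants: 1 11-bromoundecanoic acid
Product: 4 tridec-12-ynoic acid, via lithium 11-bromoundecanoate 2 (not isolated), via lithium tridec-12-ynoate 3 (not isolated)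
Conditions: LiC≡CH·H2N(CH2)2NH2 (3 equiv), DMSO, 10 °C → rt; then 1 M HCl
Reagents that add atoms: lithium acetylide–ethylenediamine complex, [Li+].[C-]#C.NCCN
Why: SN2 alkylation of an acetylide by a primary bromide: the first equivalent of lithium acetylide only deprotonates the acid to the inert carboxylate 2, the excess displaces bromide in the dipolar aprotic solvent, and the monolithiated acetylene delivers the terminal alkyne directly.

Step 2
Reactants: 4 tridec-12-ynoic acid; 5 1,3,5-trimethoxybenzene
Product: 7 1-(2,4,6-trimethoxyphenyl)tridec-12-yn-1-one, via tridec-12-ynoic trifluoroacetic anhydride 6 (not isolated)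
Conditions: (CF3CO)2O (1.2 equiv), CH2Cl2, 0 °C, 30 min; then 5 (1.1 equiv), 0 °C → rt
Reagents that add atoms: none
Why: Friedel–Crafts acylation through the mixed trifluoroacetic anhydride 6, which is electrophilic enough to acylate the strongly activated, threefold-symmetric arene 5 without a metal Lewis acid; the new acyl group deactivates the ring against a second acylation and the terminal alkyne should be inert to cold, dilute trifluoroacetic acid.

Step 3
Reactants: 7 1-(2,4,6-trimethoxyphenyl)tridec-12-yn-1-one
Product: 10 13-(4,4,5,5-tetramethyl-1,3,2-dioxaborolan-2-yl)-1-(2,4,6-trimethoxyphenyl)tridec-12-yn-1-one, via dilithium enolate acetylide 8 (not isolated), via dilithium alkynyl(isopropoxy)borate 9 (not isolated)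
Conditions: LiN(iPr)2 (2.2 equiv), THF, −78 °C, 7 added to the base; iPrOBpin (2.2 equiv), −78 °C; HCl in Et2O (4.3 equiv), −78 °C → rt; filtration under argon, evaporation; used crude
Reagents that add atoms: 2-isopropoxy-4,4,5,5-tetramethyl-1,3,2-dioxaborolane, CC(C)OB1OC(C)(C)C(C)(C)O1
Why: Lithiation–borylation of a terminal alkyne (alkynyllithium plus alkoxyborane, then anhydrous acid) run on the dianion 8: the first equivalent of amide base converts the ketone into its enolate, which shields the carbonyl and the α-protons, the second lithiates the alkyne, the acetylide adds to boron to give the ate complex 9, and HCl expels isopropanol from boron and returns the ketone, with the amine buffering the end point so that no free acid meets the alkynyl C–B bond.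

Step 4
Reactants: 10 13-(4,4,5,5-tetramethyl-1,3,2-dioxaborolan-2-yl)-1-(2,4,6-trimethoxyphenyl)tridec-12-yn-1-one; 11 2H-pyran-2-one
Product: 14 11-[2-(4,4,5,5-tetramethyl-1,3,2-dioxaborolan-2-yl)phenyl]-1-(2,4,6-trimethoxyphenyl)undecan-1-one, via bridged lactone adduct 12 (not isolated), via regioisomeric bridged lactone adduct 13 (not isolated)
Conditions: 11 (3 equiv), mesitylene (about 1 M in 10), dry and degassed, sealed tube under argon, 175 °C, 36 h
Reagents that add atoms: none
Why: The C3–C6 diene of 2H-pyran-2-one adds across the boron-bearing alkyne of 10 in a thermal (4+2) cycloaddition to give the bridged lactones 12 and 13, which at the same temperature lose carbon dioxide by retro-(4+2) fragmentation and aromatise to 14. The closest known reaction type is the thermal benzannulation of 2-pyrones with alkynyl pinacolboronates to arylboronates, a known reaction class that includes the unsubstituted pyrone and characteristically needs temperatures of this order. Ring B is closed intermolecularly, its two new bonds C1''–C6'' and C2''–C3'' arising suprafacially in one six-electron cycloaddition, and the six-membered carbocycle becomes a benzene once the lactone bridge is expelled. No stereocentre is created in 14; the two bridgehead centres of 12 and 13 are transient and vanish on aromatisation. No regiocontrol is needed because C3 to C6 of the pyrone carry only hydrogen, so both orientations of the alkyne converge on the same ortho-related chain and boron, and the required chemoselectivity (reaction at the alkyne only) is secured because the twisted aryl ketone and the electron-rich trimethoxyarene offer no other dienophile to the electron-poor diene. Excess pyrone, high concentration and strictly dry, degassed conditions are specified to offset the modest reactivity of the unactivated diene and to keep the alkynyl C–B bond from protolysis before it is locked into the robust aryl boronate.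

Step 5
Reactants: 14 11-[2-(4,4,5,5-tetramethyl-1,3,2-dioxaborolan-2-yl)phenyl]-1-(2,4,6-trimethoxyphenyl)undecan-1-one
Product: 16 11-(2-hydroxyphenyl)-1-(2,4,6-trimethoxyphenyl)undecan-1-one, via aryl pinacol borate 15 (not isolated)
Conditions: NaBO3·4H2O (3 equiv), THF/H2O (1:1), rt
Reagents that add atoms: sodium perborate tetrahydrate (dimeric peroxoborate salt, crystal water not drawn), [Na+].[Na+].O[B-]1(O)OO[B-](O)(O)OO1
Why: Oxidation of an arylboronate to a phenol by hydroperoxide addition to boron and 1,2-aryl shift from boron to oxygen, then hydrolysis of the borate 15, which places the oxygen exactly on C2''; the nearly neutral perborate should leave the hindered aryl ketone and the methyl ethers untouched.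

Step 6
Reactants: 16 11-(2-hydroxyphenyl)-1-(2,4,6-trimethoxyphenyl)undecan-1-one
Product: 18 11-(2-hydroxyphenyl)-1-(2,4,6-trihydroxyphenyl)undecan-1-one, via tetrakis(dibromoboryl) ether 17 (not isolated)
Conditions: BBr3 (8 equiv), CH2Cl2, −78 °C → rt, prolonged stirring (40 °C if the last ether lags); then ice-water
Reagents that add atoms: none
Why: Lewis-acid cleavage of aryl methyl ethers with BBr3 (bromide attacks the methyl group of the boron-bound ether); the two ethers flanking the carbonyl should fall first through chelation and the para ether last, hence the excess and long reaction time, and water hydrolyses the aryloxyboron species 17 to the free tetraphenol.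

**Compound list**

1 | 11-bromoundecanoic acid | OC(=O)CCCCCCCCCCBr | starting material
2 | lithium 11-bromoundecanoate | [Li+].[O-]C(=O)CCCCCCCCCCBr | intermediate
3 | lithium tridec-12-ynoate | [Li+].[O-]C(=O)CCCCCCCCCCC#C | intermediate
4 | tridec-12-ynoic acid | OC(=O)CCCCCCCCCCC#C | intermediate
5 | 1,3,5-trimethoxybenzene | COc1cc(OC)cc(OC)c1 | starting material
6 | tridec-12-ynoic trifluoroacetic anhydride | C#CCCCCCCCCCCC(=O)OC(=O)C(F)(F)F | intermediate
7 | 1-(2,4,6-trimethoxyphenyl)tridec-12-yn-1-one | C#CCCCCCCCCCCC(=O)c1c(OC)cc(OC)cc1OC | intermediate
8 | dilithium salt of 7 deprotonated at C2 (Z-enolate expected, geometry without consequence) and at the alkyne terminus | [Li+].[Li+].[C-]#CCCCCCCCCC/C=C(\[O-])c1c(OC)cc(OC)cc1OC | intermediate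
9 | dilithium salt carrying the same enolate and, at C13, the alkynyl(isopropoxy)pinacolborate | [Li+].[Li+].CC(C)O[B-]1(OC(C)(C)C(C)(C)O1)C#CCCCCCCCCC/C=C(\[O-])c1c(OC)cc(OC)cc1OC | intermediate
10 | 13-(4,4,5,5-tetramethyl-1,3,2-dioxaborolan-2-yl)-1-(2,4,6-trimethoxyphenyl)tridec-12-yn-1-one | CC1(C)OB(OC1(C)C)C#CCCCCCCCCCCC(=O)c1c(OC)cc(OC)cc1OC | intermediate
11 | 2H-pyran-2-one | O=c1cccco1 | starting material
12 | 2-oxabicyclo[2.2.2]octa-5,7-dien-3-one with the 11-oxo-11-(2,4,6-trimethoxyphenyl)undecyl chain on C5 (next to the carbonyl-bearing bridgehead C4) and the pinacolboryl group on C6; racemic, one enantiomer drawn | O=C1O[C@H]2C=C[C@@H]1C(CCCCCCCCCCC(=O)c1c(OC)cc(OC)cc1OC)=C2B1OC(C)(C)C(C)(C)O1 | intermediate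
13 | regioisomer of 12 with the pinacolboryl group on C5 and the chain on C6; racemic, one enantiomer drawn | O=C1O[C@H]2C=C[C@@H]1C(B1OC(C)(C)C(C)(C)O1)=C2CCCCCCCCCCC(=O)c1c(OC)cc(OC)cc1OC | intermediate
14 | 11-[2-(4,4,5,5-tetramethyl-1,3,2-dioxaborolan-2-yl)phenyl]-1-(2,4,6-trimethoxyphenyl)undecan-1-one | CC1(C)OB(OC1(C)C)c1ccccc1CCCCCCCCCCC(=O)c1c(OC)cc(OC)cc1OC | intermediate
15 | 11-{2-[(4,4,5,5-tetramethyl-1,3,2-dioxaborolan-2-yl)oxy]phenyl}-1-(2,4,6-trimethoxyphenyl)undecan-1-one | CC1(C)OB(OC1(C)C)Oc1ccccc1CCCCCCCCCCC(=O)c1c(OC)cc(OC)cc1OC | intermediate
16 | 11-(2-hydroxyphenyl)-1-(2,4,6-trimethoxyphenyl)undecan-1-one | Oc1ccccc1CCCCCCCCCCC(=O)c1c(OC)cc(OC)cc1OC | intermediate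
17 | 11-[2-(dibromoboryloxy)phenyl]-1-[2,4,6-tris(dibromoboryloxy)phenyl]undecan-1-one | BrB(Br)Oc1ccccc1CCCCCCCCCCC(=O)c1c(OB(Br)Br)cc(OB(Br)Br)cc1OB(Br)Br | intermediate
18 | 11-(2-hydroxyphenyl)-1-(2,4,6-trihydroxyphenyl)undecan-1-one | Oc1ccccc1CCCCCCCCCCC(=O)c1c(O)cc(O)cc1O | target

**Count and risks**

Total step count: 6. Longest linear sequence: 6 steps (1 → 4 → 7 → 10 → 14 → 16 → 18).

Steps most likely to fail, in descending order of risk:

1. Step 3. What may go wrong: incomplete double deprotonation, enolate side reactions on warming (self-aldol, uptake of the borate) and protolysis of the alkynyl C–B bond during the acid quench or on contact with moisture. The fallback sets out from 7 and comes back at 10 without any strong base. It is a catalytic dehydrogenative C–H borylation of the terminal alkyne with pinacolborane (CC1(C)OBOC1(C)C). The catalyst is [Cu(OTf)(CAAC)] (CAAC = 1-(2,6-diisopropylphenyl)-3,3-diethyl-5,5-dimethylpyrrolidin-2-ylidene) with catalytic NEt3 in benzene at rt, and hydrogen is released. This fallback makes no compound outside the list (entry F0). Its own hazard, hydroboration of the carbonyl, is reduced because the ketone is flanked by two ortho methoxy groups and is electronically deactivated.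

2. Step 4. What may go wrong: the cycloaddition of the unactivated diene may be slower than thermal decay of the partners. Trace water can protolyse the alkynylboronate, which would then lead to the boron-free arene, and the pyrone can oligomerise. The fallback sets out from 10 and comes back at 14. It forms the same two ring bonds at ambient temperature with buta-1,3-diene (C=CC=C) in place of the pyrone, under a low-valent cobalt catalyst generated from CoBr2(dppe), Zn and ZnI2 in CH2Cl2. This should give 11-[2-(4,4,5,5-tetramethyl-1,3,2-dioxaborolan-2-yl)cyclohexa-1,4-dien-1-yl]-1-(2,4,6-trimethoxyphenyl)undecan-1-one F1. Dehydrogenation with 2,3-dichloro-5,6-dicyano-1,4-benzoquinone (benzene, rt) should then aromatise F1 to 14.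

3. Step 1. What may go wrong: E2 elimination to the hard-to-separate undec-10-enoic acid, double alkylation of acetylene and N-alkylation of ethylenediamine may erode the displacement on the carboxylate salt. Because this is the first step, the fallback cannot start from an earlier numbered compound. It leaves 1 aside, sets out from commercial 12-hydroxydodecanoic acid F2 and comes back at 4. The alkyne is built by one-carbon homologation of an aldehyde instead of by substitution. Oxidation with catalytic TEMPO and PhI(OAc)2 in CH2Cl2 should give 12-oxododecanoic acid F3. Seyferth–Gilbert homologation with the Ohira–Bestmann reagent, dimethyl (1-diazo-2-oxopropyl)phosphonate (COP(=O)(OC)C(=[N+]=[N-])C(C)=O), K2CO3 and MeOH, followed by acidification, should then give 4.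

**Further compounds**

F0 | step 3 | none | none
F1 | step 4 | 11-[2-(4,4,5,5-tetramethyl-1,3,2-dioxaborolan-2-yl)cyclohexa-1,4-dien-1-yl]-1-(2,4,6-trimethoxyphenyl)undecan-1-one | CC1(C)OB(OC1(C)C)C1=C(CCCCCCCCCCC(=O)c2c(OC)cc(OC)cc2OC)CC=CC1
F2 | step 1 | 12-hydroxydodecanoic acid | OC(=O)CCCCCCCCCCCO
F3 | step 1 | 12-oxododecanoic acid | OC(=O)CCCCCCCCCCC=O
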